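**Plan**
Units: 1 = 7-hydroxy dihydrobenzofuran (benzo ring A), 2 = central one (ring B), 3 = 6-hydroxy one (ring C). Retrosynthetic cuts: the two aryl–vinyl bonds of the stilbene (two Suzuki–Miyaura couplings on an ethene-1,2-diyl bis(boronate)); one furan C–O bond per unit (O1–C7a in units 1 and 3, O1–C2 in unit 2); and the four C–C bonds around each C2–C3 pair (C3–aryl twice, C2–C3, C2–anisyl), all made by 1,2-shifts on boron.
Enabling feature: ring A of unit 1 carries O1 on C7a and the hydroxyl on the neighbouring C7, next to C3a. A C7–C7a aryne raised from an ortho-fluoroaryl group of an open-chain carbinol therefore takes the tethered alkoxide at C7a and leaves a C7 carbanion for borylation and oxidation.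
Forward order: three 1,2,2-triarylethanols are assembled by double Matteson homologation. West: the aryne closes the furan of unit 1 (step 5). East: copper etherification closes unit 3, its C4 bromide becomes the aryl nucleophile that starts unit 2, and acid closes unit 2. Then vinylboronate formation, fragment coupling and BBr3.
Stereochemistry: five of the six centres arise from stereospecific 1,2-shifts on boron esters of (1S,2S)-1,2-dicyclohexylethane-1,2-diol; C2 of unit 2 is set trans to C3 in the ring closure.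

Key step: step 5

Remark: the (S,S)-diol ester is taken to give, in the Matteson reaction, the α-chloride that is R when chlorine outranks the migrated carbon and that carbon outranks boron; every later displacement at that carbon goes with inversion and C–B oxidation with retention. All descriptors below follow from this rule.

**Route**

Step 1
Reactants: 1 3,5-dimethoxyphenylboronic acid; 2 (1S,2S)-1,2-dicyclohexylethane-1,2-diol
Product: 3 (4S,5S)-4,5-dicyclohexyl-2-(3,5-dimethoxyphenyl)-1,3,2-dioxaborolane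
Conditions: MgSO4, Et2O, rt
Reagents that add atoms: none
Why: Condensation of a boronic acid with a 1,2-diol (boronic ester formation) is driven by removal of water and installs the C2-symmetric director used in all later homologations.

Step 2
Reactants: 3 aryl boronate
Product: 4 (4S,5S)-2-[(R)-chloro(3,5-dimethoxyphenyl)methyl]-4,5-dicyclohexyl-1,3,2-dioxaborolane
Conditions: CH2Cl2, n-BuLi, THF, −100 °C; 3; ZnCl2, −100 °C → rt; aqueous NH4Cl work-up, used crude
Reagents that add atoms: dichloromethane, ClCCl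
Why: In this Matteson homologation LiCHCl2 adds to boron and the aryl group migrates with loss of the chloride selected by the (S,S)-diol, which should give the (αR)-chloride, while ZnCl2 speeds the 1,2-shift and binds the chloride that would epimerise the benzylic centre.

Step 3
Reactants: 4 α-chloro boronate; 5 2-bromo-4-chloro-1-fluorobenzene
Product: 7 (4S,5S)-2-[(S)-(5-chloro-2-fluorophenyl)(3,5-dimethoxyphenyl)methyl]-4,5-dicyclohexyl-1,3,2-dioxaborolane, via aryl Grignard 6 (not isolated)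
Conditions: 5, i-PrMgCl·LiCl, THF, −20 °C; then 4, −78 °C → rt
Reagents that add atoms: none
Why: Bromine–magnesium exchange gives the ortho-fluoroaryl Grignard reagent below the temperature of aryne formation, and its borate with 4 rearranges by a 1,2-shift that displaces chloride with inversion (second half of the Matteson homologation), which sets the benzhydryl carbon as S.

Step 4
Reactants: 7 (S)-diarylmethyl boronate; 8 4-methoxyphenylmagnesium bromide
Product: 11 (1S,2S)-2-(5-chloro-2-fluorophenyl)-2-(3,5-dimethoxyphenyl)-1-(4-methoxyphenyl)ethan-1-ol, via α-chloro boronate 9 (not isolated), via secondary boronate 10 (not isolated)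
Conditions: CH2Cl2, n-BuLi, THF, −100 °C; 7; ZnCl2, −100 °C → rt; 8 (3 equiv), −78 °C → rt; NaOH, 30% H2O2, 0 °C → rt
Reagents that add atoms: dichloromethane, ClCCl; hydrogen peroxide, OO
Why: A second Matteson homologation inserts the (αR)-chloromethine with retention at the migrating benzhydryl carbon, the anisyl Grignard reagent displaces chloride with inversion and alkaline peroxide oxidises the C–B bond with retention, so the carbinol carbon is set as S by the same diol, which is released.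

Step 5
Reactants: 11 (1S,2S)-triarylethanol
Product: 16 (2S,3S)-5-chloro-3-(3,5-dimethoxyphenyl)-2-(4-methoxyphenyl)-2,3-dihydro-1-benzofuran-7-ol, via dilithio carbinol 12 (not isolated), via aryne alkoxide 13 (not isolated), via C7 aryllithium 14 (not isolated), via dimethyl arylboronate 15 (not isolated)
Conditions: s-BuLi (2.2 equiv), THF, −78 °C; −78 → −20 °C; B(OMe)3, −78 °C → rt; AcOH, 30% H2O2, 0 °C → rt
Reagents that add atoms: hydrogen peroxide, OO
Why: Proposed new method: s-BuLi first forms the lithium alkoxide and then removes the ring proton next to fluorine (ortho to F, meta to Cl, the most acidic one); on warming LiF is lost to give the C7–C7a aryne 13, the alkoxide adds to C7a in a 5-exo-dig closure that makes the O1–C7a bond, and the resulting C7 aryllithium 14, ortho to the new ether oxygen, is captured by B(OMe)3 and oxidised with retention to the phenol. The closest known reactions are the anionic cyclisations of aryne-tethered nucleophiles generated from 2-fluoroaryllithiums with electrophilic quench of the new aryllithium, and the classical ring closures of arynes by tethered heteroatom nucleophiles; an alkoxide of a 1,2,2-triarylethanol has not been used in this way. No stereocentre is formed: neither the carbinol C–O bond nor the benzhydryl C–H bond is broken, so (1S,2S)-11 should give the trans (2S,3S) ring. The step needs site selectivity in the lithiation and in the addition to the aryne; the single fluorine allows only one aryne, and the two-carbon tether lets oxygen reach only C7a, which places the carbanion at C7. Deprotonation of the benzhydryl C–H is disfavoured by the neighbouring alkoxide charge at −78 °C, and butane, the only conjugate acid formed, cannot protonate the aryllithium before the borate is added.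

Step 6
Reactants: 4 α-chloro boronate; 17 1,3-dibromo-5-methoxybenzene
Product: 19 (4S,5S)-4,5-dicyclohexyl-2-[(S)-(2,6-dibromo-4-methoxyphenyl)(3,5-dimethoxyphenyl)methyl]-1,3,2-dioxaborolane, via aryllithium 18 (not isolated)
Conditions: 17, LiN(i-Pr)2, THF, −78 °C; 4, −78 °C; ZnCl2, −78 °C → rt
Reagents that add atoms: none
Why: Deprotonation between the two bromine atoms (directed ortho-metalation at the most acidic ring position) gives an aryllithium whose borate with 4 rearranges with inversion at carbon (Matteson homologation), so the benzhydryl carbon becomes S, the configuration of C3 of unit 3.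

Step 7
Reactants: 19 (S)-diarylmethyl boronate; 8 4-methoxyphenylmagnesium bromide
Product: 22 (1S,2S)-2-(2,6-dibromo-4-methoxyphenyl)-2-(3,5-dimethoxyphenyl)-1-(4-methoxyphenyl)ethan-1-ol, via α-chloro boronate 20 (not isolated), via secondary boronate 21 (not isolated)
Conditions: CH2Cl2, n-BuLi, THF, −100 °C; 19; ZnCl2, −100 °C → rt; 8 (3 equiv), −78 °C → rt; NaOH, 30% H2O2, 0 °C → rt
Reagents that add atoms: dichloromethane, ClCCl; hydrogen peroxide, OO
Why: Matteson homologation, Grignard displacement with inversion and C–B oxidation with retention, as in step 4, set the carbinol carbon as S under control of the diol.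

Step 8
Reactants: 22 (1S,2S)-triarylethanol
Product: 23 (2S,3S)-4-bromo-3-(3,5-dimethoxyphenyl)-6-methoxy-2-(4-methoxyphenyl)-2,3-dihydro-1-benzofuran
Conditions: CuI (10 mol %), 1,10-phenanthroline (20 mol %), Cs2CO3, toluene, 110 °C
Reagents that add atoms: none
Why: Copper-catalysed intramolecular Ullmann etherification forms the O1–C7a bond at either of the two equivalent ortho C–Br bonds (5-exo closure) without breaking a bond at the stereocentres, so the (1S,2S)-carbinol should give the trans (2S,3S) ring and keep one bromine at C4.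

Step 9
Reactants: 24 2-bromo-5-chlorophenol
Product: 25 1-bromo-4-chloro-2-(methoxymethoxy)benzene
Conditions: NaH, DMF, 0 °C; MOMCl, 0 °C → rt
Reagents that add atoms: chloromethyl methyl ether, COCCl
Why: O-Alkylation of the sodium phenoxide (Williamson ether synthesis) masks the future O1 of unit 2 as an acetal that survives organometallic reagents and alkaline peroxide.

Step 10
Reactants: 25 aryl bromide; 2 (1S,2S)-1,2-dicyclohexylethane-1,2-diol
Product: 28 (4S,5S)-2-[4-chloro-2-(methoxymethoxy)phenyl]-4,5-dicyclohexyl-1,3,2-dioxaborolane, via aryllithium 26 (not isolated), via lithium triisopropoxyborate 27 (not isolated)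
Conditions: n-BuLi, THF, −78 °C; B(Oi-Pr)3, −78 °C → rt; 2, AcOH, rt
Reagents that add atoms: triisopropyl borate, CC(C)OB(OC(C)C)OC(C)C
Why: Bromine–lithium exchange is much faster than any reaction of the aryl chloride, the aryllithium is trapped as a borate, and the diol displaces isopropanol on acidification (borylation followed by transesterification).

Step 11
Reactants: 28 aryl boronate
Product: 29 (4S,5S)-2-[(R)-chloro[4-chloro-2-(methoxymethoxy)phenyl]methyl]-4,5-dicyclohexyl-1,3,2-dioxaborolane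
Conditions: CH2Cl2, n-BuLi, THF, −100 °C; 28; ZnCl2, −100 °C → rt; aqueous NH4Cl work-up, used crude
Reagents that add atoms: dichloromethane, ClCCl
Why: Matteson homologation as in step 2, in which the (S,S)-diol again selects the chloride whose loss gives the (αR)-chloride.

Step 12
Reactants: 23 C4 bromide of unit 3; 29 α-chloro boronate
Product: 31 (4S,5S)-2-[(R)-[4-chloro-2-(methoxymethoxy)phenyl][(2S,3S)-3-(3,5-dimethoxyphenyl)-6-methoxy-2-(4-methoxyphenyl)-2,3-dihydro-1-benzofuran-4-yl]methyl]-4,5-dicyclohexyl-1,3,2-dioxaborolane, via aryllithium 30 (not isolated)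
Conditions: 23, n-BuLi, THF, −78 °C; 29, −78 °C; ZnCl2, −78 °C → rt
Reagents that add atoms: none
Why: Bromine–lithium exchange at C4 of unit 3 gives an aryllithium whose borate with 29 rearranges with inversion (Matteson homologation), so the new benzhydryl carbon, C3 of unit 2, is set as R by the diol independently of the two centres already present.

Step 13
Reactants: 31 (R)-diarylmethyl boronate; 8 4-methoxyphenylmagnesium bromide
Product: 34 (1S,2R)-2-[4-chloro-2-(methoxymethoxy)phenyl]-2-[(2S,3S)-3-(3,5-dimethoxyphenyl)-6-methoxy-2-(4-methoxyphenyl)-2,3-dihydro-1-benzofuran-4-yl]-1-(4-methoxyphenyl)ethan-1-ol, via α-chloro boronate 32 (not isolated), via secondary boronate 33 (not isolated)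
Conditions: CH2Cl2, n-BuLi, THF, −100 °C; 31; ZnCl2, −100 °C → rt; 8 (3 equiv), −78 °C → rt; NaOH, 30% H2O2, 0 °C → rt
Reagents that add atoms: dichloromethane, ClCCl; hydrogen peroxide, OO
Why: Matteson homologation, displacement with inversion and oxidation with retention, as in step 4, give the (1S)-carbinol, the epimer from which both an invertive and a cationic ring closure lead to the trans furan.

Step 14
Reactants: 34 (1S,2R)-carbinol
Product: 36 (2R,3R)-6-chloro-3-[(2S,3S)-3-(3,5-dimethoxyphenyl)-6-methoxy-2-(4-methoxyphenyl)-2,3-dihydro-1-benzofuran-4-yl]-2-(4-methoxyphenyl)-2,3-dihydro-1-benzofuran, via phenol 35 (not isolated)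
Conditions: TsOH·H2O (0.3 equiv), MeOH–CH2Cl2, 40 °C; evaporation; TsOH (0.1 equiv), CH2Cl2, 4 Å sieves, 0 °C → rt
Reagents that add atoms: none
Why: Acid cleaves the methoxymethyl acetal and then ionises the 4-methoxybenzylic alcohol, whose carbon is taken by the neighbouring phenol in a 5-exo-trig etherification (cyclodehydration) anti to the aryl group on C3, so C2 of unit 2 becomes R under control of C3 and of the thermodynamic preference for the trans ring.

Step 15
Reactants: 36 aryl chloride; 37 (E)-1,2-bis(4,4,5,5-tetramethyl-1,3,2-dioxaborolan-2-yl)ethene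
Product: 38 2-[(E)-2-[(2R,3R)-3-[(2S,3S)-3-(3,5-dimethoxyphenyl)-6-methoxy-2-(4-methoxyphenyl)-2,3-dihydro-1-benzofuran-4-yl]-2-(4-methoxyphenyl)-2,3-dihydro-1-benzofuran-6-yl]ethenyl]-4,4,5,5-tetramethyl-1,3,2-dioxaborolane
Conditions: Pd(OAc)2 (5 mol %), SPhos (10 mol %), K3PO4, 37 (3 equiv), THF–H2O, 60 °C
Reagents that add atoms: none
Why: Suzuki–Miyaura coupling of the aryl chloride with one boron of the excess bis(boronate) proceeds with retention of the E geometry and leaves the second boronate for the next coupling.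

Step 16
Reactants: 16 west aryl chloride; 38 east alkenylboronate
Product: 39 (2S,3S)-5-[(E)-2-[(2R,3R)-3-[(2S,3S)-3-(3,5-dimethoxyphenyl)-6-methoxy-2-(4-methoxyphenyl)-2,3-dihydro-1-benzofuran-4-yl]-2-(4-methoxyphenyl)-2,3-dihydro-1-benzofuran-6-yl]ethenyl]-3-(3,5-dimethoxyphenyl)-2-(4-methoxyphenyl)-2,3-dihydro-1-benzofuran-7-ol
Conditions: Pd(OAc)2 (5 mol %), SPhos (10 mol %), K3PO4 (3 equiv), 1,4-dioxane–H2O, 90 °C
Reagents that add atoms: none
Why: Suzuki–Miyaura coupling of an electron-rich aryl chloride with an E-alkenylboronate under a dialkylbiarylphosphine ligand retains the alkene geometry and tolerates the free phenol.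

Step 17
Reactants: 39 octamethyl ether
Product: 40 (2S,3S)-5-[(E)-2-[(2R,3R)-3-[(2S,3S)-3-(3,5-dihydroxyphenyl)-6-hydroxy-2-(4-hydroxyphenyl)-2,3-dihydro-1-benzofuran-4-yl]-2-(4-hydroxyphenyl)-2,3-dihydro-1-benzofuran-6-yl]ethenyl]-3-(3,5-dihydroxyphenyl)-2-(4-hydroxyphenyl)-2,3-dihydro-1-benzofuran-7-ol
Conditions: BBr3 (12 equiv), CH2Cl2, −78 °C → rt; MeOH, H2O
Reagents that add atoms: none
Why: Lewis-acid cleavage of the eight aryl methyl ethers (BBr3 demethylation) frees all phenols, and the three trans rings are the thermodynamic isomers, so reversible ionisation at a C2 position should not change the configuration.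

**Compound list**

1 | 3,5-dimethoxyphenylboronic acid | COc1cc(cc(OC)c1)B(O)O | starting material
2 | (1S,2S)-1,2-dicyclohexylethane-1,2-diol | O[C@@H](C1CCCCC1)[C@@H](O)C1CCCCC1 | starting material
3 | (4S,5S)-4,5-dicyclohexyl-2-(3,5-dimethoxyphenyl)-1,3,2-dioxaborolane | COc1cc(cc(OC)c1)B1O[C@@H](C2CCCCC2)[C@H](C2CCCCC2)O1 | intermediate
4 | (4S,5S)-2-[(R)-chloro(3,5-dimethoxyphenyl)methyl]-4,5-dicyclohexyl-1,3,2-dioxaborolane | COc1cc(cc(OC)c1)[C@H](Cl)B1O[C@@H](C2CCCCC2)[C@H](C2CCCCC2)O1 | intermediate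
5 | 2-bromo-4-chloro-1-fluorobenzene | Fc1ccc(Cl)cc1Br | starting material
6 | (5-chloro-2-fluorophenyl)magnesium chloride (LiCl complex) | Fc1ccc(Cl)cc1[Mg]Cl | intermediate
7 | (4S,5S)-2-[(S)-(5-chloro-2-fluorophenyl)(3,5-dimethoxyphenyl)methyl]-4,5-dicyclohexyl-1,3,2-dioxaborolane | COc1cc(cc(OC)c1)[C@@H](c1cc(Cl)ccc1F)B1O[C@@H](C2CCCCC2)[C@H](C2CCCCC2)O1 | intermediate
8 | 4-methoxyphenylmagnesium bromide | COc1ccc([Mg]Br)cc1 | starting material
9 | (4S,5S)-2-[(1R,2S)-1-chloro-2-(5-chloro-2-fluorophenyl)-2-(3,5-dimethoxyphenyl)ethyl]-4,5-dicyclohexyl-1,3,2-dioxaborolane | COc1cc(cc(OC)c1)[C@@H](c1cc(Cl)ccc1F)[C@H](Cl)B1O[C@@H](C2CCCCC2)[C@H](C2CCCCC2)O1 | intermediate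
10 | (4S,5S)-2-[(1S,2S)-2-(5-chloro-2-fluorophenyl)-2-(3,5-dimethoxyphenyl)-1-(4-methoxyphenyl)ethyl]-4,5-dicyclohexyl-1,3,2-dioxaborolane | COc1cc(cc(OC)c1)[C@@H](c1cc(Cl)ccc1F)[C@@H](c1ccc(OC)cc1)B1O[C@@H](C2CCCCC2)[C@H](C2CCCCC2)O1 | intermediate
11 | (1S,2S)-2-(5-chloro-2-fluorophenyl)-2-(3,5-dimethoxyphenyl)-1-(4-methoxyphenyl)ethan-1-ol | COc1ccc([C@H]([C@H](c2cc(Cl)ccc2F)c2cc(OC)cc(OC)c2)O)cc1 | intermediate
12 | lithium (1S,2S)-2-(5-chloro-2-fluoro-3-lithiophenyl)-2-(3,5-dimethoxyphenyl)-1-(4-methoxyphenyl)ethan-1-olate | COc1ccc([C@H]([C@H](c2cc(Cl)cc([Li])c2F)c2cc(OC)cc(OC)c2)O[Li])cc1 | intermediate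
13 | lithium (1S,2S)-2-(5-chloro-2,3-didehydrophenyl)-2-(3,5-dimethoxyphenyl)-1-(4-methoxyphenyl)ethan-1-olate (aryne) | COc1ccc([C@H]([C@H](C2=CC(Cl)=CC#C2)c2cc(OC)cc(OC)c2)O[Li])cc1 | intermediate
14 | [(2S,3S)-5-chloro-3-(3,5-dimethoxyphenyl)-2-(4-methoxyphenyl)-2,3-dihydro-1-benzofuran-7-yl]lithium | COc1ccc([C@H]2Oc3c([Li])cc(Cl)cc3[C@@H]2c2cc(OC)cc(OC)c2)cc1 | intermediate
15 | dimethyl [(2S,3S)-5-chloro-3-(3,5-dimethoxyphenyl)-2-(4-methoxyphenyl)-2,3-dihydro-1-benzofuran-7-yl]boronate | COc1ccc([C@H]2Oc3c(B(OC)OC)cc(Cl)cc3[C@@H]2c2cc(OC)cc(OC)c2)cc1 | intermediate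
16 | (2S,3S)-5-chloro-3-(3,5-dimethoxyphenyl)-2-(4-methoxyphenyl)-2,3-dihydro-1-benzofuran-7-ol | COc1ccc([C@H]2Oc3c(O)cc(Cl)cc3[C@@H]2c2cc(OC)cc(OC)c2)cc1 | intermediate
17 | 1,3-dibromo-5-methoxybenzene | COc1cc(Br)cc(Br)c1 | starting material
18 | (2,6-dibromo-4-methoxyphenyl)lithium | COc1cc(Br)c([Li])c(Br)c1 | intermediate
19 | (4S,5S)-4,5-dicyclohexyl-2-[(S)-(2,6-dibromo-4-methoxyphenyl)(3,5-dimethoxyphenyl)methyl]-1,3,2-dioxaborolane | COc1cc(cc(OC)c1)[C@@H](c1c(Br)cc(OC)cc1Br)B1O[C@@H](C2CCCCC2)[C@H](C2CCCCC2)O1 | intermediate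
20 | (4S,5S)-2-[(1R,2S)-1-chloro-2-(2,6-dibromo-4-methoxyphenyl)-2-(3,5-dimethoxyphenyl)ethyl]-4,5-dicyclohexyl-1,3,2-dioxaborolane | COc1cc(cc(OC)c1)[C@@H](c1c(Br)cc(OC)cc1Br)[C@H](Cl)B1O[C@@H](C2CCCCC2)[C@H](C2CCCCC2)O1 | intermediate
21 | (4S,5S)-4,5-dicyclohexyl-2-[(1S,2S)-2-(2,6-dibromo-4-methoxyphenyl)-2-(3,5-dimethoxyphenyl)-1-(4-methoxyphenyl)ethyl]-1,3,2-dioxaborolane | COc1cc(cc(OC)c1)[C@@H](c1c(Br)cc(OC)cc1Br)[C@@H](c1ccc(OC)cc1)B1O[C@@H](C2CCCCC2)[C@H](C2CCCCC2)O1 | intermediate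
22 | (1S,2S)-2-(2,6-dibromo-4-methoxyphenyl)-2-(3,5-dimethoxyphenyl)-1-(4-methoxyphenyl)ethan-1-ol | COc1ccc([C@H]([C@H](c2c(Br)cc(OC)cc2Br)c2cc(OC)cc(OC)c2)O)cc1 | intermediate
23 | (2S,3S)-4-bromo-3-(3,5-dimethoxyphenyl)-6-methoxy-2-(4-methoxyphenyl)-2,3-dihydro-1-benzofuran | COc1ccc([C@H]2Oc3cc(OC)cc(Br)c3[C@@H]2c2cc(OC)cc(OC)c2)cc1 | intermediate
24 | 2-bromo-5-chlorophenol | Oc1cc(Cl)ccc1Br | starting material
25 | 1-bromo-4-chloro-2-(methoxymethoxy)benzene | COCOc1cc(Cl)ccc1Br | intermediate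
26 | [4-chloro-2-(methoxymethoxy)phenyl]lithium | COCOc1cc(Cl)ccc1[Li] | intermediate
27 | lithium [4-chloro-2-(methoxymethoxy)phenyl]tri(propan-2-yloxy)borate | [Li+].COCOc1cc(Cl)ccc1[B-](OC(C)C)(OC(C)C)OC(C)C | intermediate
28 | (4S,5S)-2-[4-chloro-2-(methoxymethoxy)phenyl]-4,5-dicyclohexyl-1,3,2-dioxaborolane | COCOc1cc(Cl)ccc1B1O[C@@H](C2CCCCC2)[C@H](C2CCCCC2)O1 | intermediate
29 | (4S,5S)-2-[(R)-chloro[4-chloro-2-(methoxymethoxy)phenyl]methyl]-4,5-dicyclohexyl-1,3,2-dioxaborolane | COCOc1cc(Cl)ccc1[C@H](Cl)B1O[C@@H](C2CCCCC2)[C@H](C2CCCCC2)O1 | intermediate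
30 | [(2S,3S)-3-(3,5-dimethoxyphenyl)-6-methoxy-2-(4-methoxyphenyl)-2,3-dihydro-1-benzofuran-4-yl]lithium | COc1ccc([C@H]2Oc3cc(OC)cc([Li])c3[C@@H]2c2cc(OC)cc(OC)c2)cc1 | intermediate
31 | (4S,5S)-2-[(R)-[4-chloro-2-(methoxymethoxy)phenyl][(2S,3S)-3-(3,5-dimethoxyphenyl)-6-methoxy-2-(4-methoxyphenyl)-2,3-dihydro-1-benzofuran-4-yl]methyl]-4,5-dicyclohexyl-1,3,2-dioxaborolane | COCOc1cc(Cl)ccc1[C@@H](c1cc(OC)cc2O[C@H](c3ccc(OC)cc3)[C@@H](c3cc(OC)cc(OC)c3)c12)B1O[C@@H](C2CCCCC2)[C@H](C2CCCCC2)O1 | intermediate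
32 | (4S,5S)-2-[(1R,2R)-1-chloro-2-[4-chloro-2-(methoxymethoxy)phenyl]-2-[(2S,3S)-3-(3,5-dimethoxyphenyl)-6-methoxy-2-(4-methoxyphenyl)-2,3-dihydro-1-benzofuran-4-yl]ethyl]-4,5-dicyclohexyl-1,3,2-dioxaborolane | COCOc1cc(Cl)ccc1[C@@H](c1cc(OC)cc2O[C@H](c3ccc(OC)cc3)[C@@H](c3cc(OC)cc(OC)c3)c12)[C@H](Cl)B1O[C@@H](C2CCCCC2)[C@H](C2CCCCC2)O1 | intermediate
33 | (4S,5S)-2-[(1S,2R)-2-[4-chloro-2-(methoxymethoxy)phenyl]-2-[(2S,3S)-3-(3,5-dimethoxyphenyl)-6-methoxy-2-(4-methoxyphenyl)-2,3-dihydro-1-benzofuran-4-yl]-1-(4-methoxyphenyl)ethyl]-4,5-dicyclohexyl-1,3,2-dioxaborolane | COCOc1cc(Cl)ccc1[C@@H](c1cc(OC)cc2O[C@H](c3ccc(OC)cc3)[C@@H](c3cc(OC)cc(OC)c3)c12)[C@@H](c1ccc(OC)cc1)B1O[C@@H](C2CCCCC2)[C@H](C2CCCCC2)O1 | intermediate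
34 | (1S,2R)-2-[4-chloro-2-(methoxymethoxy)phenyl]-2-[(2S,3S)-3-(3,5-dimethoxyphenyl)-6-methoxy-2-(4-methoxyphenyl)-2,3-dihydro-1-benzofuran-4-yl]-1-(4-methoxyphenyl)ethan-1-ol | COCOc1cc(Cl)ccc1[C@@H](c1cc(OC)cc2O[C@H](c3ccc(OC)cc3)[C@@H](c3cc(OC)cc(OC)c3)c12)[C@@H](c1ccc(OC)cc1)O | intermediate
35 | (1S,2R)-2-(4-chloro-2-hydroxyphenyl)-2-[(2S,3S)-3-(3,5-dimethoxyphenyl)-6-methoxy-2-(4-methoxyphenyl)-2,3-dihydro-1-benzofuran-4-yl]-1-(4-methoxyphenyl)ethan-1-ol | Oc1cc(Cl)ccc1[C@@H](c1cc(OC)cc2O[C@H](c3ccc(OC)cc3)[C@@H](c3cc(OC)cc(OC)c3)c12)[C@@H](c1ccc(OC)cc1)O | intermediate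
36 | (2R,3R)-6-chloro-3-[(2S,3S)-3-(3,5-dimethoxyphenyl)-6-methoxy-2-(4-methoxyphenyl)-2,3-dihydro-1-benzofuran-4-yl]-2-(4-methoxyphenyl)-2,3-dihydro-1-benzofuran | Clc1ccc2c(c1)O[C@@H](c1ccc(OC)cc1)[C@@H]2c1cc(OC)cc2c1[C@H](c1cc(OC)cc(OC)c1)[C@@H](c1ccc(OC)cc1)O2 | intermediate
37 | (E)-1,2-bis(4,4,5,5-tetramethyl-1,3,2-dioxaborolan-2-yl)ethene | CC1(C)OB(/C=C/B2OC(C)(C)C(C)(C)O2)OC1(C)C | starting material
38 | 2-[(E)-2-[(2R,3R)-3-[(2S,3S)-3-(3,5-dimethoxyphenyl)-6-methoxy-2-(4-methoxyphenyl)-2,3-dihydro-1-benzofuran-4-yl]-2-(4-methoxyphenyl)-2,3-dihydro-1-benzofuran-6-yl]ethenyl]-4,4,5,5-tetramethyl-1,3,2-dioxaborolane | CC1(C)OB(/C=C/c2ccc3c(c2)O[C@@H](c2ccc(OC)cc2)[C@@H]3c2cc(OC)cc3c2[C@H](c2cc(OC)cc(OC)c2)[C@@H](c2ccc(OC)cc2)O3)OC1(C)C | intermediate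
39 | (2S,3S)-5-[(E)-2-[(2R,3R)-3-[(2S,3S)-3-(3,5-dimethoxyphenyl)-6-methoxy-2-(4-methoxyphenyl)-2,3-dihydro-1-benzofuran-4-yl]-2-(4-methoxyphenyl)-2,3-dihydro-1-benzofuran-6-yl]ethenyl]-3-(3,5-dimethoxyphenyl)-2-(4-methoxyphenyl)-2,3-dihydro-1-benzofuran-7-ol | COc1ccc([C@H]2Oc3c(O)cc(/C=C/c4ccc5c(c4)O[C@@H](c4ccc(OC)cc4)[C@@H]5c4cc(OC)cc5c4[C@H](c4cc(OC)cc(OC)c4)[C@@H](c4ccc(OC)cc4)O5)cc3[C@@H]2c2cc(OC)cc(OC)c2)cc1 | intermediate
40 | (2S,3S)-5-[(E)-2-[(2R,3R)-3-[(2S,3S)-3-(3,5-dihydroxyphenyl)-6-hydroxy-2-(4-hydroxyphenyl)-2,3-dihydro-1-benzofuran-4-yl]-2-(4-hydroxyphenyl)-2,3-dihydro-1-benzofuran-6-yl]ethenyl]-3-(3,5-dihydroxyphenyl)-2-(4-hydroxyphenyl)-2,3-dihydro-1-benzofuran-7-ol (CNP0265934.1) | Oc1ccc([C@H]2Oc3c(O)cc(/C=C/c4ccc5c(c4)O[C@@H](c4ccc(O)cc4)[C@@H]5c4cc(O)cc5c4[C@H](c4cc(O)cc(O)c4)[C@@H](c4ccc(O)cc4)O5)cc3[C@@H]2c2cc(O)cc(O)c2)cc1 | target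

**Step count and risks**

Total step count: 17. Longest linear sequence: 11 steps (1, 2, 6, 7, 8, 12, 13, 14, 15, 16, 17).

Step 5 (proposed new method). What may go wrong: metalation between the two methoxy groups of the dimethoxyphenyl ring instead of next to fluorine, intermolecular capture of the aryne, or protonation of the C7 carbanion before it is borylated, which would leave C7 without oxygen. Fallback with known chemistry, leaving the route at 4 and returning at 16: both oxygens of ring A are brought in by the aryl nucleophile and the furan is closed by acid as in step 14. Dakin oxidation (NaOH, H2O2) of commercial 3-bromo-5-chloro-2-hydroxybenzaldehyde (O=Cc1cc(Cl)cc(Br)c1O) should give 3-bromo-5-chlorobenzene-1,2-diol F1. NaH and MOMCl then give 1-bromo-5-chloro-2,3-bis(methoxymethoxy)benzene F2. Bromine–lithium exchange (n-BuLi, THF, −78 °C) gives [5-chloro-2,3-bis(methoxymethoxy)phenyl]lithium F3, which with 4 gives, as in step 3, the (S)-diarylmethyl boronate F4. Homologation to the α-chloro boronate F5, displacement by 8 to the secondary boronate F6 and oxidation, all as in step 4, give the (1S,2S)-carbinol F7. TsOH in MeOH–CH2Cl2 removes both acetals to the catechol F8, whose hydroxyl ortho to the side chain closes the furan through the 4-methoxybenzyl cation trans to the aryl group on C3, giving 16.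

Step 12. What may go wrong: the 1,2-shift of the doubly ortho-substituted aryl group in a crowded borate may be slow, so that the α-chloride epimerises or a diol oxygen migrates instead; proton transfer from the C3–H of 23 to the aryllithium is a second loss channel. Fallback, leaving the route at 23 and returning at 36: the roles are exchanged, so that the hindered aryl group migrates to the unhindered dichloromethyl carbon and the second aryl group arrives on boron. Aryllithium 30 is borylated with B(Oi-Pr)3 and esterified with (1R,2R)-1,2-dicyclohexylethane-1,2-diol (O[C@H](C1CCCCC1)[C@H](O)C1CCCCC1) and AcOH to the (4R,5R)-aryl boronate F9. LiCHCl2 and ZnCl2 then give the (αS)-chloride F10. Aryllithium 26 displaces chloride with inversion to the (R)-diarylmethyl boronate F11, the analogue of 31 with the enantiomeric diol. Homologation to the α-chloro boronate F12, displacement by 8 to the secondary boronate F13 and oxidation give the (1R,2R)-carbinol F14, the C1 epimer of 34. Under the conditions of step 14 this closes through the 4-methoxybenzyl cation to the same trans furan 36.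

Step 14. What may go wrong: the 4-methoxybenzyl cation may lose a proton or take a hydride from C3 and so scramble C3 of unit 2, or the furan of unit 3 may open under the acid. Fallback, leaving the route at 34 and returning at 36 without any new compound: the acetal is removed without protic acid (TMSOTf, 2,2'-bipyridyl, CH2Cl2, 0 °C; then H2O) and phenol 35 is isolated. The ring is then closed by intramolecular Mitsunobu etherification (PPh3, DIAD, THF, 0 °C), an SN2 displacement with inversion at the (1S)-carbinol carbon, which gives the trans (2R,3R) furan 36 without a free cation.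

**Further compounds**

F1 | step 5 | 3-bromo-5-chlorobenzene-1,2-diol | Oc1cc(Cl)cc(Br)c1O
F2 | step 5 | 1-bromo-5-chloro-2,3-bis(methoxymethoxy)benzene | COCOc1cc(Cl)cc(Br)c1OCOC
F3 | step 5 | [5-chloro-2,3-bis(methoxymethoxy)phenyl]lithium | COCOc1cc(Cl)cc([Li])c1OCOC
F4 | step 5 | (4S,5S)-2-[(S)-[5-chloro-2,3-bis(methoxymethoxy)phenyl](3,5-dimethoxyphenyl)methyl]-4,5-dicyclohexyl-1,3,2-dioxaborolane | COc1cc(cc(OC)c1)[C@@H](c1cc(Cl)cc(OCOC)c1OCOC)B1O[C@@H](C2CCCCC2)[C@H](C2CCCCC2)O1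
F5 | step 5 | (4S,5S)-2-[(1R,2S)-1-chloro-2-[5-chloro-2,3-bis(methoxymethoxy)phenyl]-2-(3,5-dimethoxyphenyl)ethyl]-4,5-dicyclohexyl-1,3,2-dioxaborolane | COc1cc(cc(OC)c1)[C@@H](c1cc(Cl)cc(OCOC)c1OCOC)[C@H](Cl)B1O[C@@H](C2CCCCC2)[C@H](C2CCCCC2)O1
F6 | step 5 | (4S,5S)-2-[(1S,2S)-2-[5-chloro-2,3-bis(methoxymethoxy)phenyl]-2-(3,5-dimethoxyphenyl)-1-(4-methoxyphenyl)ethyl]-4,5-dicyclohexyl-1,3,2-dioxaborolane | COc1cc(cc(OC)c1)[C@@H](c1cc(Cl)cc(OCOC)c1OCOC)[C@@H](c1ccc(OC)cc1)B1O[C@@H](C2CCCCC2)[C@H](C2CCCCC2)O1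
F7 | step 5 | (1S,2S)-2-[5-chloro-2,3-bis(methoxymethoxy)phenyl]-2-(3,5-dimethoxyphenyl)-1-(4-methoxyphenyl)ethan-1-ol | COc1ccc([C@H]([C@H](c2cc(Cl)cc(OCOC)c2OCOC)c2cc(OC)cc(OC)c2)O)cc1
F8 | step 5 | 5-chloro-3-[(1S,2S)-1-(3,5-dimethoxyphenyl)-2-hydroxy-2-(4-methoxyphenyl)ethyl]benzene-1,2-diol | COc1ccc([C@H]([C@H](c2cc(Cl)cc(O)c2O)c2cc(OC)cc(OC)c2)O)cc1
F9 | step 12 | (4R,5R)-4,5-dicyclohexyl-2-[(2S,3S)-3-(3,5-dimethoxyphenyl)-6-methoxy-2-(4-methoxyphenyl)-2,3-dihydro-1-benzofuran-4-yl]-1,3,2-dioxaborolane | COc1ccc([C@H]2Oc3cc(OC)cc(B4O[C@H](C5CCCCC5)[C@@H](C5CCCCC5)O4)c3[C@@H]2c2cc(OC)cc(OC)c2)cc1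
F10 | step 12 | (4R,5R)-2-[(S)-chloro[(2S,3S)-3-(3,5-dimethoxyphenyl)-6-methoxy-2-(4-methoxyphenyl)-2,3-dihydro-1-benzofuran-4-yl]methyl]-4,5-dicyclohexyl-1,3,2-dioxaborolane | COc1ccc([C@H]2Oc3cc(OC)cc([C@@H](Cl)B4O[C@H](C5CCCCC5)[C@@H](C5CCCCC5)O4)c3[C@@H]2c2cc(OC)cc(OC)c2)cc1
F11 | step 12 | (4R,5R)-2-[(R)-[4-chloro-2-(methoxymethoxy)phenyl][(2S,3S)-3-(3,5-dimethoxyphenyl)-6-methoxy-2-(4-methoxyphenyl)-2,3-dihydro-1-benzofuran-4-yl]methyl]-4,5-dicyclohexyl-1,3,2-dioxaborolane | COc1ccc([C@H]2Oc3cc(OC)cc([C@H](c4ccc(Cl)cc4OCOC)B4O[C@H](C5CCCCC5)[C@@H](C5CCCCC5)O4)c3[C@@H]2c2cc(OC)cc(OC)c2)cc1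
F12 | step 12 | (4R,5R)-2-[(1S,2R)-1-chloro-2-[4-chloro-2-(methoxymethoxy)phenyl]-2-[(2S,3S)-3-(3,5-dimethoxyphenyl)-6-methoxy-2-(4-methoxyphenyl)-2,3-dihydro-1-benzofuran-4-yl]ethyl]-4,5-dicyclohexyl-1,3,2-dioxaborolane | COc1ccc([C@H]2Oc3cc(OC)cc([C@H](c4ccc(Cl)cc4OCOC)[C@@H](Cl)B4O[C@H](C5CCCCC5)[C@@H](C5CCCCC5)O4)c3[C@@H]2c2cc(OC)cc(OC)c2)cc1
F13 | step 12 | (4R,5R)-2-[(1R,2R)-2-[4-chloro-2-(methoxymethoxy)phenyl]-2-[(2S,3S)-3-(3,5-dimethoxyphenyl)-6-methoxy-2-(4-methoxyphenyl)-2,3-dihydro-1-benzofuran-4-yl]-1-(4-methoxyphenyl)ethyl]-4,5-dicyclohexyl-1,3,2-dioxaborolane | COc1ccc([C@H]2Oc3cc(OC)cc([C@H](c4ccc(Cl)cc4OCOC)[C@H](c4ccc(OC)cc4)B4O[C@H](C5CCCCC5)[C@@H](C5CCCCC5)O4)c3[C@@H]2c2cc(OC)cc(OC)c2)cc1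
F14 | step 12 | (1R,2R)-2-[4-chloro-2-(methoxymethoxy)phenyl]-2-[(2S,3S)-3-(3,5-dimethoxyphenyl)-6-methoxy-2-(4-methoxyphenyl)-2,3-dihydro-1-benzofuran-4-yl]-1-(4-methoxyphenyl)ethan-1-ol | COc1ccc([C@H]2Oc3cc(OC)cc([C@H](c4ccc(Cl)cc4OCOC)[C@H](c4ccc(OC)cc4)O)c3[C@@H]2c2cc(OC)cc(OC)c2)cc1
F0 | step 14 | none | none
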